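The route rests on disconnecting the α-methylene-γ-butyrolactone and the tetrahydropyran at once. A hetero-Pauson–Khand [2+2+1] reaction of an aldehyde, the internal double bond of a terminal allene and CO forms the bond from the lactone O–CH carbon (C14) to the ring-fusion carbon (C1) and the bond from the methylene-bearing carbon (C15) to the lactone carbonyl (C16) in one operation, setting both new stereocentres. Because C14 and C1 are also pyran atoms, the pyran (C1, C2, C3, O, C13, C14) and the cis-fused lactone close together. The precursor is a 12-membered macrocyclic ether with CHO on C13 and a buta-2,3-dienyl group on C3, closed beforehand by a Z-selective intramolecular Wittig reaction.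

Key step: step 22

Numbering (remark): the target is numbered like a cembrane: C1 (ring-fusion CH bearing C15), C2 (CH2), C3 (pyran CH–O), C4 (C(OH)CH3), C5 (CH2), C6=C7 (Z), C8 (C(OH)CH3), C9–C11 (three CH2), C12 (CHCH3), C13 (pyran CH–O), C14 (lactone CH–O), C15 (=C), C16 (C=O), C17 (=CH2). Intermediates keep these labels; the descriptors 3R, 4S, 8R, 12S, 13R (and 1R, 14S after step 22) hold throughout. TES = triethylsilyl, PMB = 4-methoxybenzyl.

Remark on the chemistry: the acyl C16–O bond of the lactone closes in the same operation as the two C–C bonds of the key step.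

Step 1
Reactants: 1 (R)-(−)-linalool
Product: 2 (3R)-3,7-dimethyl-3-(triethylsilyloxy)octa-1,6-diene
Conditions: Et3SiOTf, 2,6-lutidine, CH2Cl2, −78 to 0 °C
Reagents that add atoms: triethylsilyl trifluoromethanesulfonate CC[Si](CC)(CC)OS(=O)(=O)C(F)(F)F
Why: Silyl triflate silylation is the standard way to protect a hindered tertiary allylic alcohol, and the C8 stereocentre comes unchanged from the chiral pool.

Step 2
Reactants: 2 (3R)-3,7-dimethyl-3-(triethylsilyloxy)octa-1,6-diene
Product: 4 (4R)-4-methyl-4-(triethylsilyloxy)hex-5-en-1-ol, via aldehyde 3 (not isolated)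
Conditions: O3, CH2Cl2/MeOH, −78 °C (Sudan Red 7B end point); then NaBH4, −78 to 0 °C
Reagents that add atoms: ozone [O-][O+]=O
Why: Chemoselective ozonolysis with reductive work-up should cleave the electron-rich trisubstituted alkene much faster than the vinyl group on the quaternary carbon, and borohydride reduces the cleavage product to the primary alcohol in the same pot.

Step 3
Reactants: 4 (4R)-4-methyl-4-(triethylsilyloxy)hex-5-en-1-ol
Product: 5 (3R)-6-bromo-3-methyl-3-(triethylsilyloxy)hex-1-ene
Conditions: CBr4, PPh3, CH2Cl2, 0 °C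
Reagents that add atoms: carbon tetrabromide BrC(Br)(Br)Br
Why: The Appel reaction converts the primary alcohol into the bromide under neutral conditions that the tertiary allylic silyl ether tolerates.

Step 4
Reactants: 6 (E)-but-2-en-1-ol
Product: 7 (2S,3S)-2,3-epoxybutan-1-ol
Conditions: Ti(OiPr)4 (10 mol %), L-(+)-diethyl tartrate (12 mol %), t-BuOOH, 4 Å MS, CH2Cl2, −20 °C
Reagents that add atoms: tert-butyl hydroperoxide CC(C)(C)OO
Why: Sharpless asymmetric epoxidation of the (E)-allylic alcohol with L-(+)-tartrate delivers oxygen to the face that gives the (2S,3S)-epoxide, which later becomes C13 and C12.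

Step 5
Reactants: 7 (2S,3S)-2,3-epoxybutan-1-ol
Product: 8 (2S,3S)-2-[(4-methoxybenzyloxy)methyl]-3-methyloxirane
Conditions: NaH, PMBCl, Bu4NI (cat.), THF/DMF, 0 °C
Reagents that add atoms: 4-methoxybenzyl chloride COc1ccc(CCl)cc1
Why: Williamson etherification of the primary alkoxide under aprotic conditions should proceed without Payne rearrangement and leaves both stereocentres untouched.

Step 6
Reactants: 5 (3R)-6-bromo-3-methyl-3-(triethylsilyloxy)hex-1-ene; 8 (2S,3S)-2-[(4-methoxybenzyloxy)methyl]-3-methyloxirane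
Product: 10 (2R,3S,7R)-1-(4-methoxybenzyloxy)-3,7-dimethyl-7-(triethylsilyloxy)non-8-en-2-ol, via Grignard reagent 9 (not isolated)
Conditions: Mg, THF, 40 °C; then CuI (10 mol %), 8, THF, −40 to 0 °C
Reagents that add atoms: none
Why: Copper-catalysed SN2 opening of the trans-epoxide by the primary Grignard reagent should occur at the methyl-bearing carbon, distal to the deactivating and bulkier CH2OPMB side, with inversion that sets C12 (S) while the C13 carbinol (R) is retained from the epoxide.

Step 7
Reactants: 10 (2R,3S,7R)-1-(4-methoxybenzyloxy)-3,7-dimethyl-7-(triethylsilyloxy)non-8-en-2-ol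
Product: 11 glycolic acid ether of 10 (C13–O–CH2–CO2H)
Conditions: NaH (3 equiv), BrCH2CO2H, THF, 0 °C to rt; acidic work-up (pH 3)
Reagents that add atoms: bromoacetic acid OC(=O)CBr
Why: Williamson O-alkylation of the secondary sodium alkoxide with sodium bromoacetate is the established entry to glycolic acid ethers of hindered secondary alcohols and brings in C3 and C4.

Step 8
Reactants: 11 glycolic acid ether of 10
Product: 13 (4S)-4-benzyl-3-(alkoxyacetyl)oxazolidin-2-one glycolate imide, via mixed pivalic anhydride 12 (not isolated)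
Conditions: t-BuCOCl, Et3N, THF, −78 to 0 °C; then (S)-4-benzyl-2-oxazolidinone/n-BuLi (premixed, THF, −78 °C), −78 to 0 °C
Reagents that add atoms: (S)-4-benzyl-2-oxazolidinone O=C1OC[C@H](Cc2ccccc2)N1
Why: Mixed-anhydride N-acylation of the lithiated oxazolidinone installs the Evans auxiliary needed for the asymmetric glycolate alkylation.

Step 9
Reactants: 13 (4S)-4-benzyl-3-(alkoxyacetyl)oxazolidin-2-one glycolate imide
Product: 15 (4S)-4-benzyl-3-[(2R)-2-alkoxypent-4-ynoyl]oxazolidin-2-one, via sodium Z-enolate 14 (not isolated)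
Conditions: NaN(SiMe3)2, THF, −78 °C; then propargyl bromide, −78 to −45 °C
Reagents that add atoms: propargyl bromide C#CCBr
Why: In this Evans-type glycolate alkylation the chelated (Z)-sodium enolate is alkylated on the face opposite the benzyl group, which sets C3 (R) and brings in C2, C1 and C15.

Step 10
Reactants: 15 (4S)-4-benzyl-3-[(2R)-2-alkoxypent-4-ynoyl]oxazolidin-2-one
Product: 16 (2R)-N-methoxy-N-methyl-2-alkoxypent-4-ynamide (Weinreb amide)
Conditions: MeNH(OMe)·HCl, AlMe3, CH2Cl2, −10 to 0 °C
Reagents that add atoms: N,O-dimethylhydroxylamine hydrochloride CNOC.Cl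
Why: Aluminium amide transamination (Weinreb amide formation) cleaves the auxiliary at the exocyclic carbonyl without epimerising C3.

Step 11
Reactants: 16 (2R)-N-methoxy-N-methyl-2-alkoxypent-4-ynamide
Product: 17 (5R)-5-alkoxyoct-1-en-7-yn-4-one (allyl ketone)
Conditions: allylMgBr (2.5 equiv), THF, −78 °C; cold pH 7 buffer quench
Reagents that add atoms: allylmagnesium bromide C=CC[Mg]Br
Why: In the Weinreb ketone synthesis the magnesium-chelated tetrahedral intermediate prevents over-addition, and a cold neutral quench should keep the β,γ-unsaturated ketone out of conjugation.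

Step 12
Reactants: 17 (5R)-5-alkoxyoct-1-en-7-yn-4-one
Product: 18 (4S,5R)-5-alkoxy-4-methyloct-1-en-7-yn-4-ol (target numbering 3R,4S)
Conditions: MeMgBr (3 equiv), THF, −78 °C
Reagents that add atoms: methylmagnesium bromide C[Mg]Br
Why: In this chelation-controlled Grignard addition magnesium bridges the carbonyl and the C3 ether oxygen, so methyl adds from the face of H3 away from the propargyl group and sets C4 (S).

Step 13
Reactants: 18 (4S,5R)-5-alkoxy-4-methyloct-1-en-7-yn-4-ol
Product: 19 bis(triethylsilyl) ether diene (C4–OTES, C8–OTES)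
Conditions: Et3SiOTf, 2,6-lutidine, CH2Cl2, −78 to 0 °C
Reagents that add atoms: triethylsilyl trifluoromethanesulfonate CC[Si](CC)(CC)OS(=O)(=O)C(F)(F)F
Why: Silyl triflate protection of the tertiary alcohol is needed so that C4–OH cannot later form a lactol or lactone with C14.

Step 14
Reactants: 19 bis(triethylsilyl) ether diene
Product: 21 C6,C7-diol, via dialdehyde 20 (not isolated)
Conditions: O3, CH2Cl2/MeOH, −78 °C (Sudan Red 7B end point); then NaBH4, −78 to 0 °C
Reagents that add atoms: ozone [O-][O+]=O
Why: Ozonolysis with borohydride work-up cleaves both terminal alkenes, which react far faster with ozone than the terminal alkyne or the anisyl ring, and gives the C6 and C7 primary alcohols.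

Step 15
Reactants: 21 C6,C7-diol
Product: 22 C6 iodide with free C7 alcohol
Conditions: I2, PPh3, imidazole, CH2Cl2, 0 °C
Reagents that add atoms: iodine II
Why: Appel-type iodination should be selective for the unhindered C6 alcohol because SN2 displacement at the neopentyl C7 carbinol is very slow.

Step 16
Reactants: 22 C6 iodide with free C7 alcohol
Product: 23 C6 iodide C7 aldehyde
Conditions: Dess–Martin periodinane, NaHCO3, CH2Cl2, 0 °C to rt
Reagents that add atoms: none
Why: Dess–Martin oxidation of the neopentyl alcohol gives a non-enolisable α-silyloxy aldehyde under buffered conditions that the iodide and silyl ethers tolerate.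

Step 17
Reactants: 23 C6 iodide C7 aldehyde
Product: 24 C6 triphenylphosphonium iodide C7 aldehyde
Conditions: PPh3, MeCN, 80 °C
Reagents that add atoms: triphenylphosphine c1ccc(cc1)P(c1ccccc1)c1ccccc1
Why: SN2 quaternisation of triphenylphosphine by the primary iodide gives the Wittig salt, and the non-enolisable aldehyde is inert to the phosphine.

Step 18
Reactants: 24 C6 triphenylphosphonium iodide C7 aldehyde
Product: 26 12-membered (Z)-macrocyclic ether with propargyl group on C3, via phosphonium ylide 25 (not isolated)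
Conditions: KN(SiMe3)2 (1.0 equiv), THF, 0.002 M, slow addition of 24, −78 °C to rt
Reagents that add atoms: none
Why: In this intramolecular Wittig olefination the salt-free non-stabilised ylide (formed selectively because the phosphonium salt is far more acidic than the terminal alkyne) should react with the hindered aldehyde under kinetic control to give the (Z)-C6=C7 alkene and close the 12-membered ring.

Step 19
Reactants: 26 12-membered (Z)-macrocyclic ether with propargyl group on C3
Product: 28 macrocyclic ether with buta-2,3-dienyl group on C3, via propargylic dicyclohexylamine 27 (not isolated)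
Conditions: (CH2O)n, CuI (0.5 equiv), Cy2NH, 1,4-dioxane, reflux
Reagents that add atoms: formaldehyde (as paraformaldehyde) C=O
Why: In the Crabbé homologation a copper-mediated Mannich reaction of the terminal alkyne is followed by intramolecular hydride transfer from the amine, which turns the propargyl group into the terminal allene (C17 added) without touching the other groups.

Step 20
Reactants: 28 macrocyclic ether with buta-2,3-dienyl group on C3
Product: 29 C14 primary alcohol
Conditions: DDQ, CH2Cl2/pH 7 buffer, 0 °C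
Reagents that add atoms: none
Why: Oxidative cleavage of the 4-methoxybenzyl ether by DDQ is orthogonal to the tertiary silyl ethers, the allene and the hindered Z alkene.

Step 21
Reactants: 29 C14 primary alcohol
Product: 30 C14 aldehyde (allenyl aldehyde)
Conditions: Dess–Martin periodinane, NaHCO3, CH2Cl2, 0 °C
Reagents that add atoms: none
Why: Buffered Dess–Martin oxidation should give the α-alkoxy aldehyde without epimerising C13, and the aldehyde is used directly.

Step 22
Reactants: 30 C14 aldehyde (allenyl aldehyde)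
Product: 31 bis(triethylsilyl) ether of the target (tricyclic α-methylene lactone)
Conditions: Ru3(CO)12 (5 mol %), CO (20 atm), 1,4-dioxane, 120 °C
Reagents that add atoms: carbon monoxide [C-]#[O+]
Why: This is a hetero-Pauson–Khand [2+2+1] cyclocarbonylation: zerovalent ruthenium binds the aldehyde C14=O and the internal allene bond C1=C15, oxidative cyclisation forms the C14–C1 bond and an oxaruthenacyclopentane, CO inserts into Ru–C15 to form the C15–C16 bond, and reductive elimination closes the acyl C16–O bond. The closest known reaction type is the Ru3(CO)12- or Mo(CO)6-mediated cyclocarbonylation of tethered allenyl aldehydes to bicyclic α-methylene-γ-butyrolactones. The tetrahydropyran closes in a 6-exo mode across the C13–O–C3 ether tether and the lactone ring is assembled on it by the [2+2+1] annulation, the five-membered metallacycle allowing only a cis ring fusion. C14 is controlled by C13: in the chair-like transition state with the macrocycle bonds C13–C12 and C3–C4 equatorial, the aldehyde oxygen should lie equatorial and anti to the C13–O bond (dipole-minimised, Cornforth-type), giving 14S. C1 follows from C14 and C3 through the cis-fused metallacycle, which puts C15 axial and trans to the C3–C4 bond, giving 1R. The step needs reaction at the internal instead of the terminal allene bond and no reaction at the Z alkene; the four-atom tether (six- against seven-membered ring) secures the first, and the absence of any other unsaturation within chelating distance of the aldehyde secures the second.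

Step 23
Reactants: 31 bis(triethylsilyl) ether of the target
Product: 32 target CNP0146755.1
Conditions: HF·pyridine, pyridine, THF, 0 °C to rt
Reagents that add atoms: none
Why: Fluoride-mediated cleavage of both tertiary triethylsilyl ethers under buffered non-basic conditions should spare the α-methylene lactone and the tertiary allylic alcohol.

Compound list

1 | (R)-(−)-linalool, (3R)-3,7-dimethylocta-1,6-dien-3-ol | C=C[C@](C)(O)CCC=C(C)C | starting material
2 | (3R)-3,7-dimethyl-3-(triethylsilyloxy)octa-1,6-diene | C=C[C@](C)(O[Si](CC)(CC)CC)CCC=C(C)C | intermediate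
3 | (4R)-4-methyl-4-(triethylsilyloxy)hex-5-enal | C=C[C@](C)(O[Si](CC)(CC)CC)CCC=O | intermediate (not isolated)
4 | (4R)-4-methyl-4-(triethylsilyloxy)hex-5-en-1-ol | C=C[C@](C)(O[Si](CC)(CC)CC)CCCO | intermediate
5 | (3R)-6-bromo-3-methyl-3-(triethylsilyloxy)hex-1-ene | C=C[C@](C)(O[Si](CC)(CC)CC)CCCBr | intermediate
6 | (E)-but-2-en-1-ol (crotyl alcohol) | C/C=C/CO | starting material
7 | (2S,3S)-2,3-epoxybutan-1-ol | OC[C@@H]1O[C@H]1C | intermediate
8 | (2S,3S)-2-[(4-methoxybenzyloxy)methyl]-3-methyloxirane | COc1ccc(COC[C@@H]2O[C@H]2C)cc1 | intermediate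
9 | (4R)-4-methyl-4-(triethylsilyloxy)hex-5-enylmagnesium bromide | C=C[C@](C)(O[Si](CC)(CC)CC)CCC[Mg]Br | intermediate (not isolated)
10 | (2R,3S,7R)-1-(4-methoxybenzyloxy)-3,7-dimethyl-7-(triethylsilyloxy)non-8-en-2-ol (13R,12S,8R) | COc1ccc(COC[C@H](O)[C@@H](C)CCC[C@@](C)(O[Si](CC)(CC)CC)C=C)cc1 | intermediate
11 | {[(2R,3S,7R)-1-(4-methoxybenzyloxy)-3,7-dimethyl-7-(triethylsilyloxy)non-8-en-2-yl]oxy}acetic acid | COc1ccc(COC[C@H](OCC(=O)O)[C@@H](C)CCC[C@@](C)(O[Si](CC)(CC)CC)C=C)cc1 | intermediate
12 | mixed anhydride of acid 11 with pivalic acid | COc1ccc(COC[C@H](OCC(=O)OC(=O)C(C)(C)C)[C@@H](C)CCC[C@@](C)(O[Si](CC)(CC)CC)C=C)cc1 | intermediate (not isolated)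
13 | (4S)-4-benzyl-3-(alkoxyacetyl)oxazolidin-2-one, alkoxy = the C13 oxygen of 10 | COc1ccc(COC[C@H](OCC(=O)N2[C@@H](Cc3ccccc3)COC2=O)[C@@H](C)CCC[C@@](C)(O[Si](CC)(CC)CC)C=C)cc1 | intermediate
14 | sodium (Z)-enolate of imide 13 | COc1ccc(COC[C@H](O/C=C(\[O-])N2[C@@H](Cc3ccccc3)COC2=O)[C@@H](C)CCC[C@@](C)(O[Si](CC)(CC)CC)C=C)cc1.[Na+] | intermediate (not isolated)
15 | (4S)-4-benzyl-3-[(2R)-2-alkoxypent-4-ynoyl]oxazolidin-2-one (3R,8R,12S,13R) | COc1ccc(COC[C@H](O[C@H](CC#C)C(=O)N2[C@@H](Cc3ccccc3)COC2=O)[C@@H](C)CCC[C@@](C)(O[Si](CC)(CC)CC)C=C)cc1 | intermediate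
16 | (2R)-N-methoxy-N-methyl-2-alkoxypent-4-ynamide (Weinreb amide; 3R,8R,12S,13R) | COc1ccc(COC[C@H](O[C@H](CC#C)C(=O)N(C)OC)[C@@H](C)CCC[C@@](C)(O[Si](CC)(CC)CC)C=C)cc1 | intermediate
17 | (5R)-5-alkoxyoct-1-en-7-yn-4-one (C4 ketone bearing allyl; 3R,8R,12S,13R) | COc1ccc(COC[C@H](O[C@H](CC#C)C(=O)CC=C)[C@@H](C)CCC[C@@](C)(O[Si](CC)(CC)CC)C=C)cc1 | intermediate
18 | (4S,5R)-5-alkoxy-4-methyloct-1-en-7-yn-4-ol (3R,4S,8R,12S,13R) | COc1ccc(COC[C@H](O[C@H](CC#C)[C@@](C)(O)CC=C)[C@@H](C)CCC[C@@](C)(O[Si](CC)(CC)CC)C=C)cc1 | intermediate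
19 | C4,C8-bis(triethylsilyl) ether of 18 (allyl on C4, vinyl on C8, propargyl on C3) | COc1ccc(COC[C@H](O[C@H](CC#C)[C@@](C)(O[Si](CC)(CC)CC)CC=C)[C@@H](C)CCC[C@@](C)(O[Si](CC)(CC)CC)C=C)cc1 | intermediate
20 | dialdehyde (C6 and C7 as CHO) | COc1ccc(COC[C@H](O[C@H](CC#C)[C@@](C)(O[Si](CC)(CC)CC)CC=O)[C@@H](C)CCC[C@@](C)(O[Si](CC)(CC)CC)C=O)cc1 | intermediate (not isolated)
21 | diol (C6 and C7 as CH2OH) | COc1ccc(COC[C@H](O[C@H](CC#C)[C@@](C)(O[Si](CC)(CC)CC)CCO)[C@@H](C)CCC[C@@](C)(O[Si](CC)(CC)CC)CO)cc1 | intermediate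
22 | C6 iodide, C7 primary alcohol | COc1ccc(COC[C@H](O[C@H](CC#C)[C@@](C)(O[Si](CC)(CC)CC)CCI)[C@@H](C)CCC[C@@](C)(O[Si](CC)(CC)CC)CO)cc1 | intermediate
23 | C6 iodide, C7 aldehyde | COc1ccc(COC[C@H](O[C@H](CC#C)[C@@](C)(O[Si](CC)(CC)CC)CCI)[C@@H](C)CCC[C@@](C)(O[Si](CC)(CC)CC)C=O)cc1 | intermediate
24 | C6 triphenylphosphonium iodide, C7 aldehyde | COc1ccc(COC[C@H](O[C@H](CC#C)[C@@](C)(O[Si](CC)(CC)CC)CC[P+](c2ccccc2)(c2ccccc2)c2ccccc2)[C@@H](C)CCC[C@@](C)(O[Si](CC)(CC)CC)C=O)cc1.[I-] | intermediate
25 | C6 phosphonium ylide, C7 aldehyde | COc1ccc(COC[C@H](O[C@H](CC#C)[C@@](C)(O[Si](CC)(CC)CC)CC=P(c2ccccc2)(c2ccccc2)c2ccccc2)[C@@H](C)CCC[C@@](C)(O[Si](CC)(CC)CC)C=O)cc1 | intermediate (not isolated)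
26 | 12-membered cyclic ether (ring: O, C3, C4, C5, C6=C7 Z, C8–C13) with CH2OPMB on C13, propargyl on C3, OTES on C4 and C8 (3R,4S,8R,12S,13R) | COc1ccc(COC[C@@H]2O[C@H](CC#C)[C@@](C)(O[Si](CC)(CC)CC)C/C=C\[C@](C)(O[Si](CC)(CC)CC)CCC[C@@H]2C)cc1 | intermediate
27 | Mannich base of 26: 4-(dicyclohexylamino)but-2-ynyl group on C3 | COc1ccc(COC[C@@H]2O[C@H](CC#CCN(C3CCCCC3)C3CCCCC3)[C@@](C)(O[Si](CC)(CC)CC)C/C=C\[C@](C)(O[Si](CC)(CC)CC)CCC[C@@H]2C)cc1 | intermediate (not isolated)
28 | macrocyclic ether with buta-2,3-dienyl group on C3 and CH2OPMB on C13 | COc1ccc(COC[C@@H]2O[C@H](CC=C=C)[C@@](C)(O[Si](CC)(CC)CC)C/C=C\[C@](C)(O[Si](CC)(CC)CC)CCC[C@@H]2C)cc1 | intermediate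
29 | macrocyclic ether with buta-2,3-dienyl group on C3 and CH2OH (C14) on C13 | OC[C@@H]1O[C@H](CC=C=C)[C@@](C)(O[Si](CC)(CC)CC)C/C=C\[C@](C)(O[Si](CC)(CC)CC)CCC[C@@H]1C | intermediate
30 | macrocyclic ether with buta-2,3-dienyl group on C3 and CHO (C14) on C13 | O=C[C@@H]1O[C@H](CC=C=C)[C@@](C)(O[Si](CC)(CC)CC)C/C=C\[C@](C)(O[Si](CC)(CC)CC)CCC[C@@H]1C | intermediate
31 | C4,C8-bis(triethylsilyl) ether of the target (1R,3R,4S,8R,12S,13R,14S; 6Z) | C=C1C(=O)O[C@@H]2[C@@H]3O[C@H](C[C@H]12)[C@@](C)(O[Si](CC)(CC)CC)C/C=C\[C@](C)(O[Si](CC)(CC)CC)CCC[C@@H]3C | intermediate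
32 | target CNP0146755.1 (1R,3R,4S,8R,12S,13R,14S; 6Z) | C=C1C(=O)O[C@@H]2[C@@H]3O[C@H](C[C@H]12)[C@@](C)(O)C/C=C\[C@](C)(O)CCC[C@@H]3C | target

Total step count: 23.
Longest linear sequence: 21 steps (steps 1–3 and 6–23; steps 4 and 5 make the epoxide on a side branch).

Steps most likely to fail

1. Step 22 (key step). The oxidative cyclisation may show poor facial selectivity at C14/C1, or the α-alkoxy aldehyde may epimerise or decarbonylate at 120 °C. The fallback forms the same two bonds one after the other at ambient temperature. It sets out from aldehyde 30. Pd-catalysed silylstannylation of the allene with Me3Si–SnBu3 ([Pd(C3H5)Cl]2 cat., THF, rt) gives an allylstannane that transfers intramolecularly to the aldehyde (C14–C1 bond); a chelating (MgBr2·OEt2) or non-chelating (BF3·OEt2) promoter can be chosen to steer the aldehyde face. This should give the cis hydroxy vinylsilane F1. Iododesilylation (N-iodosuccinimide, MeCN, 0 °C) gives the hydroxy vinyl iodide F2. Pd-catalysed carbonylative lactonisation (Pd(PPh3)4, CO 1 atm, Et3N, MeCN, 60 °C) forms C15–C16 and the lactone and comes back to the route at 31.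

2. Step 18. Intermolecular Wittig oligomerisation may compete with closure of the 12-membered ring, and some Z selectivity may be lost. The fallback closes the same bond by olefin metathesis and sets out from diene 19. C-silylation of the terminal alkyne (LiN(SiMe3)2, then i-Pr3SiOTf, THF, −78 °C), which blocks enyne metathesis, gives the silylalkyne diene F3. Ring-closing metathesis (second-generation Grubbs catalyst, toluene, high dilution, 80 °C), with chromatographic removal of any E isomer, gives the silylalkyne macrocycle F4. Selective C-desilylation (Bu4NF buffered with AcOH, THF, 0 °C) comes back to the route at 26. This fallback trades the Z-secure Wittig closure for a shorter one whose E/Z outcome is uncertain.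

3. Step 11 (with step 12). The β,γ-unsaturated ketone may isomerise into conjugation, suffer over-addition, or enolise in the following Grignard step. The fallback reverses the order of the two carbon nucleophiles and replaces chelation control by reagent control; it sets out from Weinreb amide 16. MeMgBr (THF, −78 °C) gives the robust methyl ketone F5. Allylboration with the enantiomer of B-allyl-10-phenyl-9-borabicyclo[3.3.2]decane that delivers allyl to the non-chelation (Felkin–Anh) face, followed by oxidative work-up, comes back to the route at tertiary alcohol 18.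

Further compounds

F1 | step 22 | cis hydroxy vinylsilane: pyran closed, C14–OH, 1-(trimethylsilyl)vinyl on C1, OTES on C4 and C8 | O[C@@H]1[C@@H]2O[C@H](C[C@@H]1C(=C)[Si](C)(C)C)[C@@](C)(O[Si](CC)(CC)CC)C/C=C\[C@](C)(O[Si](CC)(CC)CC)CCC[C@@H]2C
F2 | step 22 | hydroxy vinyl iodide: pyran closed, C14–OH, 1-iodovinyl on C1, OTES on C4 and C8 | O[C@@H]1[C@@H]2O[C@H](C[C@@H]1C(=C)I)[C@@](C)(O[Si](CC)(CC)CC)C/C=C\[C@](C)(O[Si](CC)(CC)CC)CCC[C@@H]2C
F3 | step 18 | diene 19 with the alkyne terminus capped by triisopropylsilyl | COc1ccc(COC[C@H](O[C@H](CC#C[Si](C(C)C)(C(C)C)C(C)C)[C@@](C)(O[Si](CC)(CC)CC)CC=C)[C@@H](C)CCC[C@@](C)(O[Si](CC)(CC)CC)C=C)cc1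
F4 | step 18 | (Z)-macrocycle 26 with the alkyne terminus capped by triisopropylsilyl | COc1ccc(COC[C@@H]2O[C@H](CC#C[Si](C(C)C)(C(C)C)C(C)C)[C@@](C)(O[Si](CC)(CC)CC)C/C=C\[C@](C)(O[Si](CC)(CC)CC)CCC[C@@H]2C)cc1
F5 | step 11 | methyl ketone: (3R)-3-alkoxyhex-5-yn-2-one, alkoxy = the C13 oxygen of 10 | COc1ccc(COC[C@H](O[C@H](CC#C)C(C)=O)[C@@H](C)CCC[C@@](C)(O[Si](CC)(CC)CC)C=C)cc1
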